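**Strategy.** The quinone ring [C1(=O), C2(OH), C3(icosyl), C4(=O), C5(OMe), C6(H)] is traced back to a squarate-derived 4-hydroxy-4-(methoxyethynyl)cyclobutenone. C1–C4, with both carbonyl carbons and the adjacent C2–O/C3–alkyl pair, are its four ring carbons, and C5(OMe)=C6(H) is the alkyne. The key step exploits the para-quinone with one unsubstituted ring carbon: heating opens the four-membered ring to an alkynylvinylketene that closes C4–C5, and the carbinol hydrogen moves to C6. The four-membered ring is thus expanded by two carbons to the fully substituted quinone at its final oxidation level in one operation. A tert-butyl ether masks the C2 hydroxyl.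

Key step: step 3

Assumption: Irisoquin D is taken from the SMILES as achiral 2-hydroxy-3-icosyl-5-methoxy-1,4-benzoquinone, and di-tert-butyl squarate is taken as a purchasable reagent.

**Step 1**
Reactants: 1 di-tert-butyl squarate (3,4-di-tert-butoxycyclobut-3-ene-1,2-dione); 2 1-bromoicosane
Product: 6 3-tert-butoxy-4-icosylcyclobut-3-ene-1,2-dione, via icosylmagnesium bromide 3 (not isolated), via bromomagnesium alkoxide adduct 4 (not isolated), via trifluoroacetate ester 5 (not isolated)
Conditions: 2, Mg, THF, reflux; add to 1, THF, −78 °C; then (CF3CO)2O, −78 to 0 °C; aq. NaHCO3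
Reagents that add atoms: none
Why: 1,2-Addition of Grignard reagent 3 to one squarate carbonyl should stop at alkoxide 4, and O-trifluoroacetylation to 5 lets the vinylogous tert-butoxy group expel trifluoroacetate and shed its tert-butyl group as isobutene, unveiling the second carbonyl (squarate 1,2-addition followed by acid-induced 1,3-carbonyl transposition).

**Step 2**
Reactants: 6 3-tert-butoxy-4-icosylcyclobut-3-ene-1,2-dione; 7 chloroacetaldehyde dimethyl acetal (2-chloro-1,1-dimethoxyethane)
Product: 9 rac-3-tert-butoxy-4-hydroxy-2-icosyl-4-(methoxyethynyl)cyclobut-2-en-1-one, via lithium methoxyacetylide 8 (not isolated)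
Conditions: 7, LiNEt2 (3 equiv, from Et2NH and n-BuLi), THF, 0 °C; then 6, THF, −78 °C; sat. aq. NH4Cl at −78 °C; crude or Et3N-deactivated silica
Reagents that add atoms: none
Why: The amide should convert 7 into acetylide 8 by loss of methanol, loss of HCl and deprotonation, and 8 should add 1,2 to the C2 carbonyl of 6, which is more electrophilic than C1 because C1 belongs to the vinylogous ester tBuO–C3=C4–C1=O (acetylide addition to a 3-alkoxy-4-alkylcyclobutenedione), giving a racemic carbinol centre that step 3 erases.

**Step 3**
Reactants: 9 rac-3-tert-butoxy-4-hydroxy-2-icosyl-4-(methoxyethynyl)cyclobut-2-en-1-one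
Product: 12 2-tert-butoxy-3-icosyl-5-methoxy-1,4-benzoquinone, via alkynylvinylketene 10 (not isolated), via aryl-phenoxyl diradical 11 (not isolated)
Conditions: toluene (degassed, 0.01 M, base-washed glassware), 110 °C
Reagents that add atoms: none
Why: Thermal conrotatory 4π ring opening of the cyclobutenone (hydroxyl rotating outward, so the alkyne lies cis to the ketene in 10) is followed by bonding of the ketene carbon to the methoxy-bearing alkyne carbon to give the aromatic aryl-radical/phenoxyl diradical 11, and transfer of the hydroxyl hydrogen to the aryl radical carbon (C6) should deliver quinone 12. The closest known reaction type is the Moore rearrangement of 4-alkynyl-4-hydroxycyclobutenones to 1,4-benzoquinones. The six-membered ring closes in the 6-endo-dig mode onto the alkyne after the four-membered ring has opened, so the net change is a ring expansion by the two alkyne carbons. No stereocentre is created, and the racemic carbinol carbon of 9 becomes the sp2 carbon C1. The step needs 6-endo closure to win over 5-exo-dig closure to a 2-(methoxymethylidene)cyclopentene-1,3-dione; the 6-endo path creates an aromatic ring, and a methoxy group, unlike aryl, silyl or ester groups, gives little stabilisation to the exocyclic vinyl radical of the 5-exo path. The substituent pattern is fixed by the connectivity of 9, and a methyl ynol ether has no β-hydrogen, so it cannot fragment by a retro-ene reaction at this temperature.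

**Step 4**
Reactants: 12 2-tert-butoxy-3-icosyl-5-methoxy-1,4-benzoquinone
Product: 13 Irisoquin D (2-hydroxy-3-icosyl-5-methoxy-1,4-benzoquinone)
Conditions: CF3CO2H, CH2Cl2, 0 °C to rt
Reagents that add atoms: none
Why: Acidolysis of the tert-butyl vinylogous ester through the tert-butyl cation (lost as isobutene) should free the C2 hydroxyl, while the methyl vinylogous ester at C5 cannot ionise and survives anhydrous acid (tert-butyl ether cleavage).

**Compound list**
1 | di-tert-butyl squarate (3,4-di-tert-butoxycyclobut-3-ene-1,2-dione) | CC(C)(C)OC1=C(OC(C)(C)C)C(=O)C1=O | starting material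
2 | 1-bromoicosane | CCCCCCCCCCCCCCCCCCCCBr | starting material
3 | icosylmagnesium bromide | CCCCCCCCCCCCCCCCCCCC[Mg]Br | intermediate
4 | bromomagnesium rac-2,3-di-tert-butoxy-1-icosyl-4-oxocyclobut-2-en-1-olate | CCCCCCCCCCCCCCCCCCCCC1([O-])C(OC(C)(C)C)=C(OC(C)(C)C)C1=O.[Mg+2].[Br-] | intermediate
5 | rac-2,3-di-tert-butoxy-1-icosyl-4-oxocyclobut-2-en-1-yl trifluoroacetate | CCCCCCCCCCCCCCCCCCCCC1(OC(=O)C(F)(F)F)C(OC(C)(C)C)=C(OC(C)(C)C)C1=O | intermediate
6 | 3-tert-butoxy-4-icosylcyclobut-3-ene-1,2-dione | CCCCCCCCCCCCCCCCCCCCC1=C(OC(C)(C)C)C(=O)C1=O | intermediate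
7 | chloroacetaldehyde dimethyl acetal (2-chloro-1,1-dimethoxyethane) | COC(CCl)OC | starting material
8 | lithium methoxyacetylide | [Li]C#COC | intermediate
9 | rac-3-tert-butoxy-4-hydroxy-2-icosyl-4-(methoxyethynyl)cyclobut-2-en-1-one | CCCCCCCCCCCCCCCCCCCCC1=C(OC(C)(C)C)C(O)(C#COC)C1=O | intermediate
10 | (Z)-3-tert-butoxy-4-hydroxy-2-icosyl-6-methoxyhexa-1,3-dien-5-yn-1-one (alkynylvinylketene) | CCCCCCCCCCCCCCCCCCCCC(=C=O)/C(OC(C)(C)C)=C(/O)C#COC | intermediate
11 | 3-tert-butoxy-4-hydroxy-2-icosyl-6-methoxyphenoxyl-5-yl diradical | CCCCCCCCCCCCCCCCCCCCC1=C([O])C(OC)=[C]C(O)=C1OC(C)(C)C | intermediate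
12 | 2-tert-butoxy-3-icosyl-5-methoxy-1,4-benzoquinone | CCCCCCCCCCCCCCCCCCCCC1=C(OC(C)(C)C)C(=O)C=C(OC)C1=O | intermediate
13 | Irisoquin D (2-hydroxy-3-icosyl-5-methoxy-1,4-benzoquinone) | CCCCCCCCCCCCCCCCCCCCC1=C(O)C(=O)C=C(OC)C1=O | target

**Total step count:** 4
**Longest linear sequence:** 4 steps (1 → 6 → 9 → 12 → 13)

**Steps most likely to fail**

Step 3 (key step). The ring closure of ketene 10 may go 5-exo instead of 6-endo, or the ynol ether may decompose on heating before the cyclobutenone opens. The fallback sets out from 9 and comes back at 12, replacing the diradical closure by a 6π electrocyclisation that can only form the six-membered ring. Semihydrogenation of the ynol ether of 9 (H2, Pd/CaCO3 poisoned with Pb(OAc)2, quinoline, EtOAc, rt) should give 3-tert-butoxy-4-hydroxy-2-icosyl-4-[(Z)-2-methoxyvinyl]cyclobut-2-en-1-one F1. Heating F1 in toluene at 110 °C should open the four-membered ring to a dienylketene that closes by 6π electrocyclisation and enolises to 2-tert-butoxy-3-icosyl-5-methoxybenzene-1,4-diol F2. Oxidation of F2 with Ag2O in Et2O should give 12.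

Step 2. Diethylamine and lithium methoxide, which accompany the in-flask generation of the acetylide, may attack the vinylogous ester of 6 in competition with the 1,2-addition. The fallback sets out from 6 and comes back at 9, building the same nucleophile free of amine and alkoxide from trichloroethylene. Trichloroethylene with NaOMe in MeOH/THF (elimination–addition) should give (E)-1,2-dichloro-1-methoxyethene F3. Two equivalents of n-BuLi in Et2O at −78 °C should remove HCl to give chloro(methoxy)ethyne F4 and then exchange its chlorine for lithium to give 8. Addition of this solution to 6 at −78 °C and an NH4Cl quench should give 9.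

Step 1. The acid released in the trifluoroacetic anhydride-induced transposition may also cleave the remaining tert-butyl ether, and the long-chain Grignard reagent may add sluggishly or twice at low temperature. The fallback sets out from 3 and comes back at 13, changing the protecting group and the end game. Addition of 3 to purchased diisopropyl squarate (THF, −78 °C, NH4Cl quench) should give rac-4-hydroxy-4-icosyl-2,3-diisopropoxycyclobut-2-en-1-one F5, which can be isolated. Catalytic conc. HCl in CH2Cl2 should convert F5 into 3-icosyl-4-isopropoxycyclobut-3-ene-1,2-dione F6. Acetylide 8, used as in step 2, should give rac-4-hydroxy-2-icosyl-3-isopropoxy-4-(methoxyethynyl)cyclobut-2-en-1-one F7. Thermolysis as in step 3 should give 2-isopropoxy-3-icosyl-5-methoxy-1,4-benzoquinone F8. BCl3 in CH2Cl2 at −78 °C should cleave the secondary isopropyl ether in preference to the methyl ether and give 13.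

**Further compounds**
F1 | step 3 | 3-tert-butoxy-4-hydroxy-2-icosyl-4-[(Z)-2-methoxyvinyl]cyclobut-2-en-1-one (racemic) | CCCCCCCCCCCCCCCCCCCCC1=C(OC(C)(C)C)C(O)(/C=C\OC)C1=O
F2 | step 3 | 2-tert-butoxy-3-icosyl-5-methoxybenzene-1,4-diol | CCCCCCCCCCCCCCCCCCCCc1c(O)c(OC)cc(O)c1OC(C)(C)C
F3 | step 2 | (E)-1,2-dichloro-1-methoxyethene | CO/C(Cl)=C\Cl
F4 | step 2 | chloro(methoxy)ethyne | COC#CCl
F5 | step 1 | rac-4-hydroxy-4-icosyl-2,3-diisopropoxycyclobut-2-en-1-one | CCCCCCCCCCCCCCCCCCCCC1(O)C(OC(C)C)=C(OC(C)C)C1=O
F6 | step 1 | 3-icosyl-4-isopropoxycyclobut-3-ene-1,2-dione | CCCCCCCCCCCCCCCCCCCCC1=C(OC(C)C)C(=O)C1=O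
F7 | step 1 | rac-4-hydroxy-2-icosyl-3-isopropoxy-4-(methoxyethynyl)cyclobut-2-en-1-one | CCCCCCCCCCCCCCCCCCCCC1=C(OC(C)C)C(O)(C#COC)C1=O
F8 | step 1 | 2-isopropoxy-3-icosyl-5-methoxy-1,4-benzoquinone | CCCCCCCCCCCCCCCCCCCCC1=C(OC(C)C)C(=O)C=C(OC)C1=O
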